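**Retrosynthetic overview**
1. The strategy rests on ring A carrying O1 on C8a and the C4 acyl carbon on the neighbouring C4a; this ortho O/acyl pair is what an aryne (C4a≡C8a) leaves when it inserts into the O–C(acyl) bond of a carboxylate.
2. Ring C is opened at O1–C2 to a 2'-hydroxy α,β-epoxy ketone (22), which is cut at C8a–O1 and C4a–C4 into the hexasubstituted 2-silylaryl triflate 15 and the (2R,3S)-glycidate 20.
3. 15 comes from phloroglucinol: directed metalation/prenylation (C6), dibromination, Br/Li exchange and alkylation with (R)-lavandulyl triflate (C8), then retro-Brook shift and triflation (C4a/C8a).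
4. 20 comes from 2,4-dihydroxybenzaldehyde: Horner–Wadsworth–Emmons olefination, Shi epoxidation with the L-series catalyst, silanolate ester cleavage.
5. Ring order: A and B are bought and decorated; the oxirane is made in step 11; ring C is closed last (step 14) by 6-endo epoxide opening; deprotection follows.

Key step: step 13

Assumption: the glycidic acid partner is made at the ester oxidation level and used as its anhydrous potassium salt, because a free 3-(2,4-dialkoxyphenyl)glycidic acid decarboxylates with epoxide opening and the corresponding epoxy alcohol is too acid-labile for a titanium-mediated epoxidation and oxidation sequence.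

**Route**

Step 1
Reactants: 1 phloroglucinol (benzene-1,3,5-triol)
Product: 2 5-[(triisopropylsilyl)oxy]benzene-1,3-diol
Conditions: TIPSCl (0.5 equiv relative to 1), imidazole, DMF, 0 °C → rt; excess 1 and bis-ether removed by chromatography
Reagents that add atoms: chlorotriisopropylsilane, CC(C)[Si](Cl)(C(C)C)C(C)C
Why: Statistical O-silylation with the triol in excess should give mainly the mono-ether, and the bulky non-coordinating TIPS group marks the oxygen that later becomes the C8a triflate.

Step 2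
Reactants: 2 5-[(triisopropylsilyl)oxy]benzene-1,3-diol
Product: 3 [3,5-bis(methoxymethoxy)phenoxy]triisopropylsilane
Conditions: MOMCl (2.6 equiv), i-Pr2NEt (3 equiv), CH2Cl2, 0 °C → rt
Reagents that add atoms: chloromethyl methyl ether, COCCl
Why: O-Alkylation of both free phenols gives MOM ethers that serve as metalation directors and as acid-labile protecting groups for O5 and O7.

Step 3
Reactants: 3 [3,5-bis(methoxymethoxy)phenoxy]triisopropylsilane; 4 prenyl bromide (1-bromo-3-methylbut-2-ene)
Product: 6 [3,5-bis(methoxymethoxy)-4-(3-methylbut-2-en-1-yl)phenoxy]triisopropylsilane, via aryllithium 5 (not isolated)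
Conditions: n-BuLi (1.2 equiv), THF, 0 °C → rt; CuBr·SMe2 (0.2 equiv), −40 °C; then 4, −40 °C → rt
Reagents that add atoms: none
Why: Directed ortho-metalation should occur at the only CH flanked by two MOM ethers (the TIPS ether shields its own ortho positions), and copper-mediated SN2 allylation places the prenyl group on the future C6.

Step 4
Reactants: 6 [3,5-bis(methoxymethoxy)-4-(3-methylbut-2-en-1-yl)phenoxy]triisopropylsilane
Product: 7 [2,6-dibromo-3,5-bis(methoxymethoxy)-4-(3-methylbut-2-en-1-yl)phenoxy]triisopropylsilane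
Conditions: NBS (2.1 equiv), solid NaHCO3, MeCN–CH2Cl2, −30 → 0 °C, dark
Reagents that add atoms: N-bromosuccinimide, O=C1CCC(=O)N1Br
Why: Electrophilic aromatic bromination of the two remaining equivalent positions of the trioxygenated ring should be much faster than attack of NBS on the trisubstituted olefin in an aprotic buffered medium at low temperature.

Step 5
Reactants: 8 (R)-lavandulol [(2R)-5-methyl-2-(prop-1-en-2-yl)hex-4-en-1-ol]
Product: 9 (2R)-5-methyl-2-(prop-1-en-2-yl)hex-4-en-1-yl trifluoromethanesulfonate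
Conditions: Tf2O (1.1 equiv), 2,6-lutidine (1.3 equiv), CH2Cl2, −78 °C; cold pentane/silica plug; used at once
Reagents that add atoms: triflic anhydride, O=S(=O)(OS(=O)(=O)C(F)(F)F)C(F)(F)F
Why: O-Sulfonylation of the primary alcohol gives the most reactive leaving group for the β-branched carbon, and the stereocentre is one carbon away from the reacting centre and is not touched.

Step 6
Reactants: 7 [2,6-dibromo-3,5-bis(methoxymethoxy)-4-(3-methylbut-2-en-1-yl)phenoxy]triisopropylsilane; 9 (2R)-5-methyl-2-(prop-1-en-2-yl)hex-4-en-1-yl trifluoromethanesulfonate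
Product: 11 {2-bromo-3,5-bis(methoxymethoxy)-4-(3-methylbut-2-en-1-yl)-6-[(2S)-5-methyl-2-(prop-1-en-2-yl)hex-4-en-1-yl]phenoxy}triisopropylsilane, via aryllithium 10 (not isolated)
Conditions: 7 (1.2 equiv), n-BuLi (1.2 equiv), Et2O–THF, −78 °C; then 9 (1.0 equiv), −78 → −30 °C
Reagents that add atoms: none
Why: Single bromine–lithium exchange of the symmetric dibromide, followed by SN2 alkylation of the aryllithium with the primary triflate, should attach the lavandulyl chain at the future C8 with its stereocentre intact (the descriptor changes to S only through CIP priorities) and leave the second bromine as the C4a marker.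

Step 7
Reactants: 11 {2-bromo-3,5-bis(methoxymethoxy)-4-(3-methylbut-2-en-1-yl)-6-[(2S)-5-methyl-2-(prop-1-en-2-yl)hex-4-en-1-yl]phenoxy}triisopropylsilane
Product: 12 2-bromo-3,5-bis(methoxymethoxy)-4-(3-methylbut-2-en-1-yl)-6-[(2S)-5-methyl-2-(prop-1-en-2-yl)hex-4-en-1-yl]phenol
Conditions: TBAF (1.1 equiv), THF, 0 °C; then H2O
Reagents that add atoms: none
Why: Fluoride-mediated cleavage of the aryl silyl ether should free the C8a phenol without affecting the aryl bromide, the MOM ethers or the olefins.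

Step 8
Reactants: 12 2-bromo-3,5-bis(methoxymethoxy)-4-(3-methylbut-2-en-1-yl)-6-[(2S)-5-methyl-2-(prop-1-en-2-yl)hex-4-en-1-yl]phenol
Product: 15 3,5-bis(methoxymethoxy)-4-(3-methylbut-2-en-1-yl)-2-[(2S)-5-methyl-2-(prop-1-en-2-yl)hex-4-en-1-yl]-6-(trimethylsilyl)phenyl trifluoromethanesulfonate, via O-trimethylsilyl ether 13 (not isolated), via lithium silylphenoxide 14 (not isolated)
Conditions: (i) HMDS, THF, 65 °C, evaporate; (ii) n-BuLi (1.1 equiv), THF, −100 → −78 °C; (iii) PhNTf2 (1.2 equiv), −78 °C → rt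
Reagents that add atoms: hexamethyldisilazane, C[Si](C)(C)N[Si](C)(C)C; N-phenylbis(trifluoromethanesulfonimide), O=S(=O)(N(c1ccccc1)S(=O)(=O)C(F)(F)F)C(F)(F)F
Why: O-Silylation, bromine–lithium exchange and anionic 1,3 O→C silyl migration (retro-Brook rearrangement) should give the ortho-silyl phenoxide, which is trapped as the triflate; this is the standard one-pot conversion of an ortho-bromophenol into a 2-(trimethylsilyl)aryl triflate.

Step 9
Reactants: 16 2,4-dihydroxybenzaldehyde
Product: 17 2,4-bis(methoxymethoxy)benzaldehyde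
Conditions: MOMCl (3 equiv), i-Pr2NEt (4 equiv), CH2Cl2, 0 °C → reflux
Reagents that add atoms: chloromethyl methyl ether, COCCl
Why: O-Alkylation of both phenols (the hydrogen-bonded 2-OH needs the excess and warming) gives fluoride-inert, acid-labile ethers for the B ring.

Step 10
Reactants: 17 2,4-bis(methoxymethoxy)benzaldehyde
Product: 18 ethyl (2E)-3-[2,4-bis(methoxymethoxy)phenyl]prop-2-enoate
Conditions: (EtO)2P(O)CH2CO2Et, NaH, THF, 0 °C → rt
Reagents that add atoms: triethyl phosphonoacetate, CCOC(=O)CP(=O)(OCC)OCC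
Why: Horner–Wadsworth–Emmons olefination of an aryl aldehyde with a stabilised phosphonate should give the E-cinnamate needed for a trans-oxirane.

Step 11
Reactants: 18 ethyl (2E)-3-[2,4-bis(methoxymethoxy)phenyl]prop-2-enoate
Product: 19 ethyl (2R,3S)-3-[2,4-bis(methoxymethoxy)phenyl]oxirane-2-carboxylate
Conditions: L-fructose-derived 4,5-di-O-acetyl-1,2-O-isopropylidene ketone (enantiomer of the acetate-type Shi ketone, 0.3 equiv), Oxone, NaHCO3, Bu4NHSO4 (cat.), MeCN–aq. Na2EDTA, 0 °C
Reagents that add atoms: potassium peroxymonosulfate (Oxone), OOS(=O)(=O)[O-].[K+]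
Why: Shi epoxidation transfers oxygen from the chiral dioxirane stereospecifically to the E-olefin (trans-oxirane); the acetate-type ketone is the variant suited to cinnamate esters and its D-series form is known to give the (2S,3R) series, so the L-enantiomer should set C2 (R) and C3 (S) together, while the buffered medium and the ester group protect the electron-rich benzylic oxirane.

Step 12
Reactants: 19 ethyl (2R,3S)-3-[2,4-bis(methoxymethoxy)phenyl]oxirane-2-carboxylate
Product: 20 potassium (2R,3S)-3-[2,4-bis(methoxymethoxy)phenyl]oxirane-2-carboxylate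
Conditions: KOSiMe3 (1.0 equiv), THF, 0 °C → rt; filter, dry in vacuo
Reagents that add atoms: potassium trimethylsilanolate, C[Si](C)(C)[O-].[K+]
Why: Anhydrous silanolate cleavage of the ester should give the dry potassium carboxylate directly, so the decarboxylation-prone free acid is never formed and no proton source is carried into the aryne step.

Step 13
Reactants: 15 3,5-bis(methoxymethoxy)-4-(3-methylbut-2-en-1-yl)-2-[(2S)-5-methyl-2-(prop-1-en-2-yl)hex-4-en-1-yl]-6-(trimethylsilyl)phenyl trifluoromethanesulfonate; 20 potassium (2R,3S)-3-[2,4-bis(methoxymethoxy)phenyl]oxirane-2-carboxylate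
Product: 22 [(2R,3S)-3-[2,4-bis(methoxymethoxy)phenyl]oxiran-2-yl]{2-hydroxy-4,6-bis(methoxymethoxy)-5-(3-methylbut-2-en-1-yl)-3-[(2S)-5-methyl-2-(prop-1-en-2-yl)hex-4-en-1-yl]phenyl}methanone, via aryne 21 (not isolated)
Conditions: 20 (1.5 equiv), KF (3 equiv), 18-crown-6 (3 equiv), THF, 0 °C → rt, slow addition of 15; pH 7 phosphate buffer
Reagents that add atoms: none
Why: Proposed new method: fluoride removes the silyl group of 15 and triflate leaves to give aryne 21 (C4a≡C8a), the carboxylate oxygen of 20 adds to C8a, and the aryl anion formed at C4a attacks the adjacent ester carbonyl (4-exo-trig) to give a benzoxete alkoxide that opens to the C4a ketone and the C8a phenoxide, an anionic Fries-type 1,3 O→C acyl shift. The closest known reactions are the insertion of arynes into the O–C(acyl) bond of aryl, alkenyl and alkyl carboxylic acids to give ortho-hydroxyaryl ketones and the anionic ortho-Fries rearrangement; a glycidate partner and a fully substituted aryne have not been shown. No ring is closed and no stereocentre is made; the oxirane carbons are spectators because the medium is aprotic, the oxirane C–H is not enolisable and the Z-ester conformation keeps the oxirane out of reach of the aryl anion. The step needs addition at C8a and not at C4a, which the inductively withdrawing C5–O(MOM) should secure by polarising the aryne so that negative charge develops at C4a next to oxygen, against only a modest steric bias from the C8 methylene. It also needs acyl capture to outrun protonation of the aryl anion, which the preformed anhydrous potassium carboxylate in THF should secure, since no O–H acid and no acidic solvent such as MeCN is present. Keeping 20 in excess, adding 15 slowly and quenching into neutral buffer should keep the product phenoxide from adding to a second aryne or opening the oxirane.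

Step 14
Reactants: 22 [(2R,3S)-3-[2,4-bis(methoxymethoxy)phenyl]oxiran-2-yl]{2-hydroxy-4,6-bis(methoxymethoxy)-5-(3-methylbut-2-en-1-yl)-3-[(2S)-5-methyl-2-(prop-1-en-2-yl)hex-4-en-1-yl]phenyl}methanone
Product: 23 (2R,3R)-2-[2,4-bis(methoxymethoxy)phenyl]-3-hydroxy-5,7-bis(methoxymethoxy)-6-(3-methylbut-2-en-1-yl)-8-[(2S)-5-methyl-2-(prop-1-en-2-yl)hex-4-en-1-yl]-2,3-dihydro-4H-chromen-4-one
Conditions: CSA (0.1 equiv), CH2Cl2, −20 → 0 °C
Reagents that add atoms: none
Why: In this acid-catalysed cyclisation of a 2'-hydroxychalcone epoxide to a dihydroflavonol, the C8a phenol should open the oxirane at the benzylic carbon (6-endo, favoured by the 2,4-dialkoxyphenyl group that carries the developing positive charge) with inversion, so the trans-epoxide gives the 2,3-trans ring with C3 (R) retained and C2 (R) set; any ionisation at C2 should still converge on the diequatorial trans isomer.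

Step 15
Reactants: 23 (2R,3R)-2-[2,4-bis(methoxymethoxy)phenyl]-3-hydroxy-5,7-bis(methoxymethoxy)-6-(3-methylbut-2-en-1-yl)-8-[(2S)-5-methyl-2-(prop-1-en-2-yl)hex-4-en-1-yl]-2,3-dihydro-4H-chromen-4-one
Product: 24 (2R,3R)-2-(2,4-dihydroxyphenyl)-3,5,7-trihydroxy-6-(3-methylbut-2-en-1-yl)-8-[(2S)-5-methyl-2-(prop-1-en-2-yl)hex-4-en-1-yl]-2,3-dihydro-4H-chromen-4-one (CNP0207904.2)
Conditions: 3 M aq. HCl–MeOH (1:5), rt → 40 °C
Reagents that add atoms: none
Why: Acid-catalysed acetal methanolysis should remove the four MOM ethers under conditions commonly tolerated by prenylated flavanones, and C2 and C3 are not affected because the 2,3-trans arrangement is the thermodynamic one.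

**Compound list**
1 | phloroglucinol | Oc1cc(O)cc(O)c1 | starting material
2 | 5-[(triisopropylsilyl)oxy]benzene-1,3-diol | Oc1cc(O)cc(O[Si](C(C)C)(C(C)C)C(C)C)c1 | intermediate
3 | [3,5-bis(methoxymethoxy)phenoxy]triisopropylsilane | COCOc1cc(OCOC)cc(O[Si](C(C)C)(C(C)C)C(C)C)c1 | intermediate
4 | prenyl bromide | CC(C)=CCBr | starting material
5 | [2,6-bis(methoxymethoxy)-4-(triisopropylsilyloxy)phenyl]lithium | [Li]c1c(OCOC)cc(O[Si](C(C)C)(C(C)C)C(C)C)cc1OCOC | intermediate
6 | [3,5-bis(methoxymethoxy)-4-(3-methylbut-2-en-1-yl)phenoxy]triisopropylsilane | COCOc1cc(O[Si](C(C)C)(C(C)C)C(C)C)cc(OCOC)c1CC=C(C)C | intermediate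
7 | [2,6-dibromo-3,5-bis(methoxymethoxy)-4-(3-methylbut-2-en-1-yl)phenoxy]triisopropylsilane | COCOc1c(CC=C(C)C)c(OCOC)c(Br)c(O[Si](C(C)C)(C(C)C)C(C)C)c1Br | intermediate
8 | (R)-lavandulol | C=C(C)[C@@H](CC=C(C)C)CO | starting material
9 | (2R)-5-methyl-2-(prop-1-en-2-yl)hex-4-en-1-yl trifluoromethanesulfonate | C=C(C)[C@@H](CC=C(C)C)COS(=O)(=O)C(F)(F)F | intermediate
10 | [3-bromo-4,6-bis(methoxymethoxy)-5-(3-methylbut-2-en-1-yl)-2-(triisopropylsilyloxy)phenyl]lithium | COCOc1c(CC=C(C)C)c(OCOC)c(Br)c(O[Si](C(C)C)(C(C)C)C(C)C)c1[Li] | intermediate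
11 | {2-bromo-3,5-bis(methoxymethoxy)-4-(3-methylbut-2-en-1-yl)-6-[(2S)-5-methyl-2-(prop-1-en-2-yl)hex-4-en-1-yl]phenoxy}triisopropylsilane | C=C(C)[C@@H](CC=C(C)C)Cc1c(OCOC)c(CC=C(C)C)c(OCOC)c(Br)c1O[Si](C(C)C)(C(C)C)C(C)C | intermediate
12 | 2-bromo-3,5-bis(methoxymethoxy)-4-(3-methylbut-2-en-1-yl)-6-[(2S)-5-methyl-2-(prop-1-en-2-yl)hex-4-en-1-yl]phenol | C=C(C)[C@@H](CC=C(C)C)Cc1c(OCOC)c(CC=C(C)C)c(OCOC)c(Br)c1O | intermediate
13 | O-trimethylsilyl ether of 12 | C=C(C)[C@@H](CC=C(C)C)Cc1c(OCOC)c(CC=C(C)C)c(OCOC)c(Br)c1O[Si](C)(C)C | intermediate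
14 | lithium 3,5-bis(methoxymethoxy)-4-(3-methylbut-2-en-1-yl)-2-[(2S)-5-methyl-2-(prop-1-en-2-yl)hex-4-en-1-yl]-6-(trimethylsilyl)phenolate | C=C(C)[C@@H](CC=C(C)C)Cc1c(OCOC)c(CC=C(C)C)c(OCOC)c([Si](C)(C)C)c1[O-].[Li+] | intermediate
15 | 3,5-bis(methoxymethoxy)-4-(3-methylbut-2-en-1-yl)-2-[(2S)-5-methyl-2-(prop-1-en-2-yl)hex-4-en-1-yl]-6-(trimethylsilyl)phenyl trifluoromethanesulfonate (aryne precursor) | C=C(C)[C@@H](CC=C(C)C)Cc1c(OCOC)c(CC=C(C)C)c(OCOC)c([Si](C)(C)C)c1OS(=O)(=O)C(F)(F)F | intermediate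
16 | 2,4-dihydroxybenzaldehyde | O=Cc1ccc(O)cc1O | starting material
17 | 2,4-bis(methoxymethoxy)benzaldehyde | O=Cc1ccc(OCOC)cc1OCOC | intermediate
18 | ethyl (2E)-3-[2,4-bis(methoxymethoxy)phenyl]prop-2-enoate | CCOC(=O)/C=C/c1ccc(OCOC)cc1OCOC | intermediate
19 | ethyl (2R,3S)-3-[2,4-bis(methoxymethoxy)phenyl]oxirane-2-carboxylate | CCOC(=O)[C@@H]1O[C@H]1c1ccc(OCOC)cc1OCOC | intermediate
20 | potassium (2R,3S)-3-[2,4-bis(methoxymethoxy)phenyl]oxirane-2-carboxylate | [K+].[O-]C(=O)[C@@H]1O[C@H]1c1ccc(OCOC)cc1OCOC | intermediate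
21 | 3,5-bis(methoxymethoxy)-4-(3-methylbut-2-en-1-yl)-6-[(2S)-5-methyl-2-(prop-1-en-2-yl)hex-4-en-1-yl]-1,2-didehydrobenzene (C4a≡C8a aryne) | C=C(C)[C@@H](CC=C(C)C)CC1=C(OCOC)C(CC=C(C)C)=C(OCOC)C#C1 | intermediate
22 | [(2R,3S)-3-[2,4-bis(methoxymethoxy)phenyl]oxiran-2-yl]{2-hydroxy-4,6-bis(methoxymethoxy)-5-(3-methylbut-2-en-1-yl)-3-[(2S)-5-methyl-2-(prop-1-en-2-yl)hex-4-en-1-yl]phenyl}methanone | C=C(C)[C@@H](CC=C(C)C)Cc1c(OCOC)c(CC=C(C)C)c(OCOC)c(C(=O)[C@@H]2O[C@H]2c2ccc(OCOC)cc2OCOC)c1O | intermediate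
23 | (2R,3R)-2-[2,4-bis(methoxymethoxy)phenyl]-3-hydroxy-5,7-bis(methoxymethoxy)-6-(3-methylbut-2-en-1-yl)-8-[(2S)-5-methyl-2-(prop-1-en-2-yl)hex-4-en-1-yl]-2,3-dihydro-4H-chromen-4-one | C=C(C)[C@@H](CC=C(C)C)Cc1c(OCOC)c(CC=C(C)C)c(OCOC)c2c1O[C@H](c1ccc(OCOC)cc1OCOC)[C@@H](O)C2=O | intermediate
24 | (2R,3R)-2-(2,4-dihydroxyphenyl)-3,5,7-trihydroxy-6-(3-methylbut-2-en-1-yl)-8-[(2S)-5-methyl-2-(prop-1-en-2-yl)hex-4-en-1-yl]-2,3-dihydro-4H-chromen-4-one | C=C(C)[C@@H](CC=C(C)C)Cc1c(O)c(CC=C(C)C)c(O)c2c1O[C@H](c1ccc(O)cc1O)[C@@H](O)C2=O | target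

**Step count**
Total: 15 steps. Longest linear sequence: 10 steps (1, 2, 3, 4, 6, 7, 8, 13, 14, 15).

**Steps most likely to fail**

Step 13 (proposed new method). The C4a aryl anion may be protonated before it captures the acyl group, the carboxylate may add at the wrong aryne carbon, or the product phenoxide may open the oxirane prematurely in the basic medium. The fallback uses a Weinreb ketone synthesis; it sets out from 20 and 11 and returns at 22. Salt 20 is coupled with N,O-dimethylhydroxylamine hydrochloride (EDC, HOBt, N-methylmorpholine, CH2Cl2, 0 °C) to give the (2R,3S)-Weinreb amide F1. Bromide 11 is converted by bromine–lithium exchange (t-BuLi, Et2O, −78 °C) into the C4a aryllithium F2, which is acylated by F1 to the 2'-O-TIPS epoxy ketone F3. Buffered desilylation (TBAF/AcOH, THF, 0 °C) then gives 22.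

Step 6. E2 loss of triflic acid from 9 (the β-hydrogen is tertiary and allylic) or slow SN2 attack of the hindered aryllithium at the β-branched carbon, which would leave time for silyl migration, may erode the coupling. The fallback reverses the polarity by a Negishi coupling; it sets out from 8 and 7 and returns at 11. Alcohol 8 is converted (I2, PPh3, imidazole, CH2Cl2) into (R)-lavandulyl iodide F4. Iodine–lithium exchange (t-BuLi, pentane–Et2O, −78 °C) gives (R)-lavandulyllithium F5, which is transmetalated with ZnBr2 to (R)-lavandulylzinc bromide F6. Palladium-catalysed coupling of F6 with an excess of dibromide 7 (Pd(OAc)2/SPhos, THF, rt → 50 °C) should give 11.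

Step 15. While the hindered C7 MOM ether is still being cleaved, the liberated 5- and 7-hydroxyls or methanol may add under acid catalysis to the prenyl and isopropenyl olefins. The fallback avoids Brønsted acid; it sets out from 23 and returns at 24. Treatment of 23 with TESOTf and 2,2'-bipyridyl (CH2Cl2, 0 °C → rt) exchanges the four aryl MOM ethers for triethylsilyl ethers and silylates 3-OH, giving the pentakis(triethylsilyl) ether F7. Et3N·3HF (THF, rt) then frees the five hydroxyls to give 24.

**Further compounds**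
F1 | step 13 | (2R,3S)-3-[2,4-bis(methoxymethoxy)phenyl]-N-methoxy-N-methyloxirane-2-carboxamide | CON(C)C(=O)[C@@H]1O[C@H]1c1ccc(OCOC)cc1OCOC
F2 | step 13 | {2,4-bis(methoxymethoxy)-3-(3-methylbut-2-en-1-yl)-5-[(2S)-5-methyl-2-(prop-1-en-2-yl)hex-4-en-1-yl]-6-(triisopropylsilyloxy)phenyl}lithium | C=C(C)[C@@H](CC=C(C)C)Cc1c(OCOC)c(CC=C(C)C)c(OCOC)c([Li])c1O[Si](C(C)C)(C(C)C)C(C)C
F3 | step 13 | [(2R,3S)-3-[2,4-bis(methoxymethoxy)phenyl]oxiran-2-yl]{2,4-bis(methoxymethoxy)-3-(3-methylbut-2-en-1-yl)-5-[(2S)-5-methyl-2-(prop-1-en-2-yl)hex-4-en-1-yl]-6-(triisopropylsilyloxy)phenyl}methanone | C=C(C)[C@@H](CC=C(C)C)Cc1c(OCOC)c(CC=C(C)C)c(OCOC)c(C(=O)[C@@H]2O[C@H]2c2ccc(OCOC)cc2OCOC)c1O[Si](C(C)C)(C(C)C)C(C)C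
F4 | step 6 | (2R)-1-iodo-5-methyl-2-(prop-1-en-2-yl)hex-4-ene [(R)-lavandulyl iodide] | C=C(C)[C@@H](CC=C(C)C)CI
F5 | step 6 | [(2R)-5-methyl-2-(prop-1-en-2-yl)hex-4-en-1-yl]lithium | C=C(C)[C@@H](CC=C(C)C)C[Li]
F6 | step 6 | [(2R)-5-methyl-2-(prop-1-en-2-yl)hex-4-en-1-yl]zinc bromide | C=C(C)[C@@H](CC=C(C)C)C[Zn]Br
F7 | step 15 | (2R,3R)-2-[2,4-bis(triethylsilyloxy)phenyl]-3,5,7-tris(triethylsilyloxy)-6-(3-methylbut-2-en-1-yl)-8-[(2S)-5-methyl-2-(prop-1-en-2-yl)hex-4-en-1-yl]-2,3-dihydro-4H-chromen-4-one | C=C(C)[C@@H](CC=C(C)C)Cc1c(O[Si](CC)(CC)CC)c(CC=C(C)C)c(O[Si](CC)(CC)CC)c2c1O[C@H](c1ccc(O[Si](CC)(CC)CC)cc1O[Si](CC)(CC)CC)[C@@H](O[Si](CC)(CC)CC)C2=O
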